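**Plan**
Cuts, in retrosynthetic order: C18–OH (C–H hydroxylation directed by the 3β-OH); O9–C13 (oxa-Michael onto a 15,16-butenolide); C11–C12 (opening of a 9α,11-spiro-epoxide); C8–C17 (enolate methylation); then C2–C3 and C5–C10 in one event.
That event: in a 1-(1-methylcyclopropyl)cyclopentyl silyl ether with a CMe2–CHO group on the neighbouring ring carbon, a cyclopropane CH2 (C2) attacks the aldehyde carbon (C3) and C5 shifts from C9 to C10; ring A closes and the cyclopentane C5–C6–C7–C8–C9 is enlarged to ring B.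
Features that allow it: C1 and C2 are unsubstituted methylenes on the methyl-bearing quaternary C10, so C10/C1/C2 can be a 1-methylcyclopropyl ring; C9 carries oxygen (pinacol terminus, later the spiro ether); C3 is a carbinol (aldehyde); C4 can be CMe2 because C18 is oxidised last.
Forward order: cyclopentenol → Ireland–Claisen (C4–C5) → anti-epoxide/hydride (C9 carbinol) → rings A and B together → C8 methyl → C9 side chain → butenolide → spiro-tetrahydrofuran and lactone → C18–OH.
Stereochemistry: C5 from a CBS reduction carried over by the [3,3] shift; C10 and C3 from the key step; C8 thermodynamic; C9 from α-face epoxidation; C13 from the oxa-Michael closure; C4 from equatorial-methyl-selective C–H silylation.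

Key step: step 9

Remark: atoms are cited by the labdane numbers of the target, also in the precursors (C17 on C8, C18 α and C19 β on C4, C20 on C10; α is the face opposite the C10 methyl).

Step 1
Reactants: 1 2-iodocyclopent-2-en-1-one
Product: 2 (S)-2-iodocyclopent-2-en-1-ol
Conditions: (R)-2-methyl-CBS-oxazaborolidine ((R)-1-methyl-3,3-diphenylhexahydropyrrolo[1,2-c][1,3,2]oxazaborole, 10 mol%), BH3·SMe2, THF, −20 °C; MeOH quench
Reagents that add atoms: none
Why: Corey–Bakshi–Shibata reduction, in which the oxazaborolidine–borane complex binds the ketone with the iodoalkene carbon as the large group and delivers hydride to one face, should give the (S)-allylic alcohol that later fixes C5.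

Step 2
Reactants: 2 (S)-2-iodocyclopent-2-en-1-ol; 3 1-bromo-1-methylcyclopropane
Product: 6 (S)-2-(1-methylcyclopropyl)cyclopent-2-en-1-ol, via 1-methylcyclopropyllithium 4 (not isolated), via (1-methylcyclopropyl)zinc chloride 5 (not isolated)
Conditions: 3, t-BuLi (2 equiv), Et2O, −78 °C; ZnCl2, THF, −78 → 0 °C; then 2, Pd(OAc)2 (3 mol%), SPhos (6 mol%), THF, 40 °C
Reagents that add atoms: none
Why: Negishi cross-coupling of the vinyl iodide with a cyclopropylzinc reagent (fast transmetalation, no β-hydride pathway, free hydroxyl tolerated by the organozinc) should install the 1-methylcyclopropyl group without touching the carbinol center.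

Step 3
Reactants: 6 (S)-2-(1-methylcyclopropyl)cyclopent-2-en-1-ol; 7 2-methylpropanoyl chloride
Product: 8 (S)-2-(1-methylcyclopropyl)cyclopent-2-en-1-yl 2-methylpropanoate
Conditions: pyridine, DMAP (5 mol%), CH2Cl2, 0 → 23 °C
Reagents that add atoms: none
Why: DMAP-catalyzed acylation of a secondary alcohol by an acid chloride, which affects no stereocenter.

Step 4
Reactants: 8 (S)-2-(1-methylcyclopropyl)cyclopent-2-en-1-yl 2-methylpropanoate
Product: 12 methyl 2-methyl-2-[(1R)-2-(1-methylcyclopropyl)cyclopent-2-en-1-yl]propanoate, via trimethylsilyl ketene acetal 9 (not isolated), via trimethylsilyl ester 10 (not isolated), via carboxylic acid 11 (not isolated)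
Conditions: LiN(iPr)2, THF, −78 °C; Me3SiCl, −78 → 65 °C; 1 M HCl; then Me3SiCHN2, MeOH/toluene, 0 °C
Reagents that add atoms: (trimethylsilyl)diazomethane, C[Si](C)(C)C=[N+]=[N-]
Why: Ireland–Claisen rearrangement, whose [3,3] shift is suprafacial on the cyclopentenyl unit, should pass the carbinol configuration on to C5 while the quaternary C4 is formed and the alkene moves to C8=C9; the acid is then methylated.

Step 5
Reactants: 12 methyl 2-methyl-2-[(1R)-2-(1-methylcyclopropyl)cyclopent-2-en-1-yl]propanoate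
Product: 13 methyl 2-methyl-2-[(1R,2S,5R)-1-(1-methylcyclopropyl)-6-oxabicyclo[3.1.0]hexan-2-yl]propanoate
Conditions: mCPBA, NaHCO3, CH2Cl2, 0 °C
Reagents that add atoms: meta-chloroperoxybenzoic acid, OOC(=O)c1cccc(Cl)c1
Why: Prilezhaev epoxidation of the electron-rich trisubstituted alkene should occur on the face opposite the bulky CMe2 group on the adjacent C5.

Step 6
Reactants: 13 methyl 2-methyl-2-[(1R,2S,5R)-1-(1-methylcyclopropyl)-6-oxabicyclo[3.1.0]hexan-2-yl]propanoate
Product: 14 2-[(1S,2R)-2-hydroxy-2-(1-methylcyclopropyl)cyclopentyl]-2-methylpropan-1-ol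
Conditions: LiAlH4, THF, 0 → 65 °C
Reagents that add atoms: none
Why: LiAlH4 reduces the ester and opens the epoxide by SN2 hydride attack at the less substituted C8, which leaves the tertiary C9 carbinol with its oxygen trans to the CMe2 group and the cyclopropyl ring cis to it.

Step 7
Reactants: 14 2-[(1S,2R)-2-hydroxy-2-(1-methylcyclopropyl)cyclopentyl]-2-methylpropan-1-ol
Product: 15 2-[(1S,2R)-2-hydroxy-2-(1-methylcyclopropyl)cyclopentyl]-2-methylpropanal
Conditions: TEMPO (10 mol%), PhI(OAc)2, CH2Cl2, 23 °C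
Reagents that add atoms: none
Why: the TEMPO/PhI(OAc)2 oxidation is selective for the primary alcohol, the tertiary carbinol cannot be oxidised, and the trans arrangement disfavors lactol formation.

Step 8
Reactants: 15 2-[(1S,2R)-2-hydroxy-2-(1-methylcyclopropyl)cyclopentyl]-2-methylpropanal
Product: 16 2-methyl-2-[(1S,2R)-2-(1-methylcyclopropyl)-2-(triethylsilyloxy)cyclopentyl]propanal
Conditions: Et3SiOTf, 2,6-lutidine, CH2Cl2, −78 → 0 °C
Reagents that add atoms: triethylsilyl trifluoromethanesulfonate, CC[Si](CC)(CC)OS(=O)(=O)C(F)(F)F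
Why: silylation of the hindered tertiary alcohol by a silyl triflate under lutidine buffering, to which the non-enolizable aldehyde is inert.

Step 9
Reactants: 16 2-methyl-2-[(1S,2R)-2-(1-methylcyclopropyl)-2-(triethylsilyloxy)cyclopentyl]propanal
Product: 17 (4aS,6S,8aS)-5,5,8a-trimethyl-6-(triethylsilyloxy)octahydronaphthalen-1(2H)-one
Conditions: Et3SiOTf (0.2 equiv), 2,6-di-tert-butyl-4-methylpyridine (0.3 equiv), CH2Cl2, −78 → −40 °C
Reagents that add atoms: none
Why: Proposed new method: the silyl triflate activates the neopentyl aldehyde, a cyclopropane CH2 (C2) attacks C3 with cleavage of the C2–C10 bond (homo-Prins), and the tertiary cation developing at C10 is intercepted as it forms by 1,2-shift of the anti-periplanar ring carbon C5 from C9 to C10 (semipinacol), the C9 silyloxy group collapsing to the ketone and releasing Et3Si+ to triflate, so that the promoter turns over and the silyl group ends on O3. The closest known reaction types are the Prins–pinacol ring-enlarging annulations of 1-alkenylcycloalkanol silyl ethers and the Lewis-acid opening of cyclopropanes by carbonyl electrophiles (cyclopropylmethylsilane homoallylation, acylation of cyclopropanes); here the cyclopropane takes the role of the alkene, which moves the new bond to C2 and so makes the ring six-membered. Ring A closes 6-exo at the carbonyl carbon through a chair as C5 bridges to C10, and ring B arises by one-carbon enlargement of the cyclopentane to the cyclohexanone. C5 migrates with retention and keeps the configuration fixed in step 4; C10 is formed with inversion (C5 enters anti to the leaving C2), and the chair that puts the small C10 methyl, not ring carbon C9, axial and 1,3 to the axial C4 methyl should be preferred, which gives the trans ring fusion, while the activated carbonyl oxygen sits equatorial and gives the 3β-silyl ether. The step needs C5, not C8, to migrate and the aldehyde, not the tertiary cyclopropylcarbinyl silyl ether, to be ionized: the more substituted C5–C9 bond is the one held anti-periplanar by the tether to C3, and low temperature, a catalytic promoter and a hindered pyridine should keep the C9–O bond intact.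

Step 10
Reactants: 17 (4aS,6S,8aS)-5,5,8a-trimethyl-6-(triethylsilyloxy)octahydronaphthalen-1(2H)-one
Product: 18 (2R,4aS,6S,8aS)-2,5,5,8a-tetramethyl-6-(triethylsilyloxy)octahydronaphthalen-1(2H)-one
Conditions: LiN(iPr)2, THF, −78 °C; MeI, −78 → 0 °C; then NaOMe (cat.), MeOH, 23 °C
Reagents that add atoms: iodomethane, CI
Why: enolate alkylation at C8, the only enolizable position because C10 is quaternary, should place the methyl anti to the axial C10 methyl, and the equatorial 8α-methyl is also the epimer favored on equilibration.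

Step 11
Reactants: 18 (2R,4aS,6S,8aS)-2,5,5,8a-tetramethyl-6-(triethylsilyloxy)octahydronaphthalen-1(2H)-one
Product: 19 (2R,4aR,6S,8aS)-2,5,5,8a-tetramethyl-1-methylidene-6-(triethylsilyloxy)decahydronaphthalene
Conditions: Ph3PCH3Br, KOtBu, toluene, 90 °C
Reagents that add atoms: methyltriphenylphosphonium bromide, C[P+](c1ccccc1)(c1ccccc1)c1ccccc1.[Br-]
Why: Wittig methylenation under the KOtBu/hot toluene conditions used for hindered ketones, with C8 remaining in its thermodynamic configuration.

Step 12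
Reactants: 19 (2R,4aR,6S,8aS)-2,5,5,8a-tetramethyl-1-methylidene-6-(triethylsilyloxy)decahydronaphthalene
Product: 20 (1R,2R,4aS,6S,8aS)-2,5,5,8a-tetramethyl-6-(triethylsilyloxy)octahydro-2H-spiro[naphthalene-1,2'-oxirane]
Conditions: mCPBA, NaHCO3, CH2Cl2, 0 °C
Reagents that add atoms: meta-chloroperoxybenzoic acid, OOC(=O)c1cccc(Cl)c1
Why: Prilezhaev epoxidation of the exocyclic alkene from the α face, opposite the adjacent axial C10 methyl, should set the C9–O bond α and C11 β.

Step 13
Reactants: 20 (1R,2R,4aS,6S,8aS)-2,5,5,8a-tetramethyl-6-(triethylsilyloxy)octahydro-2H-spiro[naphthalene-1,2'-oxirane]; 21 3-(chloromethyl)furan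
Product: 23 (1R,2R,4aS,6S,8aS)-1-[2-(furan-3-yl)ethyl]-2,5,5,8a-tetramethyl-6-(triethylsilyloxy)decahydronaphthalen-1-ol, via (furan-3-ylmethyl)magnesium chloride 22 (not isolated)
Conditions: 21, Mg, THF, 0 °C; then CuI (10 mol%), 20, THF, −30 → 23 °C; aq. NH4Cl
Reagents that add atoms: none
Why: copper-catalyzed SN2 opening of the spiro-epoxide at its CH2 terminus (C11) by the furylmethyl Grignard reagent leaves C9 untouched, and CuI should suppress attack through the furan 2-position.

Step 14
Reactants: 23 (1R,2R,4aS,6S,8aS)-1-[2-(furan-3-yl)ethyl]-2,5,5,8a-tetramethyl-6-(triethylsilyloxy)decahydronaphthalen-1-ol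
Product: 25 4-{2-[(1R,2R,4aS,6S,8aS)-1-hydroxy-2,5,5,8a-tetramethyl-6-(triethylsilyloxy)decahydronaphthalen-1-yl]ethyl}-5-hydroxyfuran-2(5H)-one, via furan endoperoxide 24 (not isolated)
Conditions: O2, visible light, rose bengal (cat.), iPr2NEt, CH2Cl2, −78 °C
Reagents that add atoms: dioxygen, O=O
Why: [4+2] addition of singlet oxygen to the furan followed by Kornblum–DeLaMare-type fragmentation of the endoperoxide, in which the hindered base removes the less hindered C15–H, should give the β-substituted γ-hydroxybutenolide with the carbonyl at C15.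

Step 15
Reactants: 25 4-{2-[(1R,2R,4aS,6S,8aS)-1-hydroxy-2,5,5,8a-tetramethyl-6-(triethylsilyloxy)decahydronaphthalen-1-yl]ethyl}-5-hydroxyfuran-2(5H)-one
Product: 27 (13R)-9α,13-epoxy-3β-(triethylsilyloxy)labdan-15,16-olide, via hydroxy butenolide 26 (not isolated)
Conditions: NaBH4, EtOH, 0 °C; aq. HCl to pH 3, 23 °C; then DBU (0.3 equiv), CH2Cl2, 23 °C
Reagents that add atoms: none
Why: NaBH4 reduces the ring-opened aldehyde form of the lactol, relactonization gives the 15,16-butenolide, and 5-exo-trig oxa-Michael addition of the 9α-alkoxide to C13 closes the spiro-tetrahydrofuran, the flat sp2 C14–H edge of the butenolide being expected to lie toward the congested C10 side, which corresponds to 13R.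

Step 16
Reactants: 27 (13R)-9α,13-epoxy-3β-(triethylsilyloxy)labdan-15,16-olide
Product: 28 (13R)-9α,13-epoxy-3β-hydroxylabdan-15,16-olide
Conditions: HF·pyridine, THF, 0 → 23 °C
Reagents that add atoms: none
Why: fluoride cleavage of the secondary triethylsilyl ether, to which lactone and ether are inert.

Step 17
Reactants: 28 (13R)-9α,13-epoxy-3β-hydroxylabdan-15,16-olide
Product: 31 (13R)-9α,13-epoxy-3β,18-dihydroxylabdan-15,16-olide, via diethyl(hydrido)silyl ether 29 (not isolated), via oxasilolane 30 (not isolated)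
Conditions: Et2SiH2, [Ir(cod)OMe]2 (0.5 mol%), THF, 23 °C; then [Ir(cod)OMe]2 (2 mol%), 3,4,7,8-tetramethyl-1,10-phenanthroline (5 mol%), norbornene, THF, 100 °C; then H2O2, KHCO3, THF/MeOH, 50 °C; dilute HCl work-up
Reagents that add atoms: hydrogen peroxide, OO
Why: hydroxyl-directed iridium-catalyzed γ-C–H silylation followed by Tamao–Fleming oxidation should functionalize the equatorial 4α-methyl (C18) through a strain-free five-membered oxasilolane, the axial 4β-methyl being 1,3-diaxial to C20, so that C4 becomes the stereocenter with CH2OH α.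

**Compound list**
1 | 2-iodocyclopent-2-en-1-one | O=C1CCC=C1I | starting material
2 | (S)-2-iodocyclopent-2-en-1-ol | O[C@H]1CCC=C1I | intermediate
3 | 1-bromo-1-methylcyclopropane | CC1(Br)CC1 | starting material
4 | 1-methylcyclopropyllithium | [Li]C1(C)CC1 | intermediate
5 | (1-methylcyclopropyl)zinc chloride | Cl[Zn]C1(C)CC1 | intermediate
6 | (S)-2-(1-methylcyclopropyl)cyclopent-2-en-1-ol | O[C@H]1CCC=C1C2(C)CC2 | intermediate
7 | 2-methylpropanoyl chloride | CC(C)C(Cl)=O | starting material
8 | (S)-2-(1-methylcyclopropyl)cyclopent-2-en-1-yl 2-methylpropanoate | CC(C)C(=O)O[C@H]1CCC=C1C2(C)CC2 | intermediate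
9 | 2-methyl-1-{[(1S)-2-(1-methylcyclopropyl)cyclopent-2-en-1-yl]oxy}-1-(trimethylsilyloxy)prop-1-ene | CC(C)=C(O[Si](C)(C)C)O[C@H]1CCC=C1C2(C)CC2 | intermediate
10 | trimethylsilyl 2-methyl-2-[(1R)-2-(1-methylcyclopropyl)cyclopent-2-en-1-yl]propanoate | C[Si](C)(C)OC(=O)C(C)(C)[C@@H]1CCC=C1C2(C)CC2 | intermediate
11 | 2-methyl-2-[(1R)-2-(1-methylcyclopropyl)cyclopent-2-en-1-yl]propanoic acid | OC(=O)C(C)(C)[C@@H]1CCC=C1C2(C)CC2 | intermediate
12 | methyl 2-methyl-2-[(1R)-2-(1-methylcyclopropyl)cyclopent-2-en-1-yl]propanoate | COC(=O)C(C)(C)[C@@H]1CCC=C1C2(C)CC2 | intermediate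
13 | methyl 2-methyl-2-[(1R,2S,5R)-1-(1-methylcyclopropyl)-6-oxabicyclo[3.1.0]hexan-2-yl]propanoate | COC(=O)C(C)(C)[C@@H]1CC[C@H]2O[C@@]12C3(C)CC3 | intermediate
14 | 2-[(1S,2R)-2-hydroxy-2-(1-methylcyclopropyl)cyclopentyl]-2-methylpropan-1-ol | OCC(C)(C)[C@@H]1CCC[C@]1(O)C2(C)CC2 | intermediate
15 | 2-[(1S,2R)-2-hydroxy-2-(1-methylcyclopropyl)cyclopentyl]-2-methylpropanal | O=CC(C)(C)[C@@H]1CCC[C@]1(O)C2(C)CC2 | intermediate
16 | 2-methyl-2-[(1S,2R)-2-(1-methylcyclopropyl)-2-(triethylsilyloxy)cyclopentyl]propanal | O=CC(C)(C)[C@@H]1CCC[C@]1(O[Si](CC)(CC)CC)C2(C)CC2 | intermediate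
17 | (4aS,6S,8aS)-5,5,8a-trimethyl-6-(triethylsilyloxy)octahydronaphthalen-1(2H)-one | C1CC[C@H]2C(C)(C)[C@@H](O[Si](CC)(CC)CC)CC[C@]2(C)C1=O | intermediate
18 | (2R,4aS,6S,8aS)-2,5,5,8a-tetramethyl-6-(triethylsilyloxy)octahydronaphthalen-1(2H)-one | C[C@@H]1CC[C@H]2C(C)(C)[C@@H](O[Si](CC)(CC)CC)CC[C@]2(C)C1=O | intermediate
19 | (2R,4aR,6S,8aS)-2,5,5,8a-tetramethyl-1-methylidene-6-(triethylsilyloxy)decahydronaphthalene | C[C@@H]1CC[C@H]2C(C)(C)[C@@H](O[Si](CC)(CC)CC)CC[C@]2(C)C1=C | intermediate
20 | (1R,2R,4aS,6S,8aS)-2,5,5,8a-tetramethyl-6-(triethylsilyloxy)octahydro-2H-spiro[naphthalene-1,2'-oxirane] (epoxide oxygen α) | C[C@@H]1CC[C@H]2C(C)(C)[C@@H](O[Si](CC)(CC)CC)CC[C@]2(C)[C@@]13CO3 | intermediate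
21 | 3-(chloromethyl)furan | ClCc1ccoc1 | starting material
22 | (furan-3-ylmethyl)magnesium chloride | Cl[Mg]Cc1ccoc1 | intermediate
23 | (1R,2R,4aS,6S,8aS)-1-[2-(furan-3-yl)ethyl]-2,5,5,8a-tetramethyl-6-(triethylsilyloxy)decahydronaphthalen-1-ol | C[C@@H]1CC[C@H]2C(C)(C)[C@@H](O[Si](CC)(CC)CC)CC[C@]2(C)[C@@]1(O)CCc1ccoc1 | intermediate
24 | singlet-oxygen adduct of 23 (2,3,7-trioxabicyclo[2.2.1]hept-5-ene, substituted at C5; bridgehead epimers) | C[C@@H]1CC[C@H]2C(C)(C)[C@@H](O[Si](CC)(CC)CC)CC[C@]2(C)[C@@]1(O)CCC1=CC3OOC1O3 | intermediate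
25 | 4-{2-[(1R,2R,4aS,6S,8aS)-1-hydroxy-2,5,5,8a-tetramethyl-6-(triethylsilyloxy)decahydronaphthalen-1-yl]ethyl}-5-hydroxyfuran-2(5H)-one (lactol epimers) | C[C@@H]1CC[C@H]2C(C)(C)[C@@H](O[Si](CC)(CC)CC)CC[C@]2(C)[C@@]1(O)CCC1=CC(=O)OC1O | intermediate
26 | 4-{2-[(1R,2R,4aS,6S,8aS)-1-hydroxy-2,5,5,8a-tetramethyl-6-(triethylsilyloxy)decahydronaphthalen-1-yl]ethyl}furan-2(5H)-one | C[C@@H]1CC[C@H]2C(C)(C)[C@@H](O[Si](CC)(CC)CC)CC[C@]2(C)[C@@]1(O)CCC1=CC(=O)OC1 | intermediate
27 | (13R)-9α,13-epoxy-3β-(triethylsilyloxy)labdan-15,16-olide (5αH, 8α-methyl, 10β-methyl) | C[C@@H]1CC[C@H]2C(C)(C)[C@@H](O[Si](CC)(CC)CC)CC[C@]2(C)[C@@]12CC[C@@]1(COC(=O)C1)O2 | intermediate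
28 | (13R)-9α,13-epoxy-3β-hydroxylabdan-15,16-olide | C[C@@H]1CC[C@H]2C(C)(C)[C@@H](O)CC[C@]2(C)[C@@]12CC[C@@]1(COC(=O)C1)O2 | intermediate
29 | 3-O-diethyl(hydrido)silyl ether of 28 | C[C@@H]1CC[C@H]2C(C)(C)[C@@H](O[SiH](CC)CC)CC[C@]2(C)[C@@]12CC[C@@]1(COC(=O)C1)O2 | intermediate
30 | 3-O,18-C-diethylsilanediyl derivative (1,2-oxasilolane fused at C3–C4, CH2Si on the α face) | C[C@@H]1CC[C@H]2[C@]3(C)C[Si](CC)(CC)O[C@H]3CC[C@]2(C)[C@@]12CC[C@@]1(COC(=O)C1)O2 | intermediate
31 | (13R)-9α,13-epoxy-3β,18-dihydroxylabdan-15,16-olide, (3S,4R,5S,8R,9R,10S,13R) | C[C@@H]1CC[C@H]2[C@](C)(CO)[C@@H](O)CC[C@]2(C)[C@@]12CC[C@@]1(COC(=O)C1)O2 | target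

**Count and risks**
Total steps: 17. Longest linear sequence: 17 steps (1 → 31).

1. Step 9 (proposed new method). What may go wrong: ionization of the tertiary cyclopropylcarbinyl silyl ether before the aldehyde is engaged, migration of C8 in place of C5, or loss of the trans selectivity at the ring fusion.

2. Step 15. What may go wrong: poor facial selectivity of the oxa-Michael addition at C13, or erosion through retro-Michael opening. The fallback sets C13 by a chiral catalyst before the ring is closed; it sets out from spiro-epoxide 20 and returns at 27. The dianion of 3-methylbut-3-en-1-ol (n-BuLi, TMEDA) should open 20 at C11 to the homoallylic alcohol F1. Vanadium-catalyzed asymmetric epoxidation directed by the C15 hydroxyl (VO(OiPr)3, chiral bishydroxamic acid ligand, cumene hydroperoxide) should give the (13S)-13,16-epoxide F2. Camphorsulfonic acid should then let the 9α-hydroxyl open the epoxide 5-exo at C13 with inversion to the (13R)-tetrahydrofuran diol F3, and TEMPO/PhI(OAc)2 oxidative lactonization, starting at the less hindered C15 hydroxyl, should give 27.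

3. Step 17. What may go wrong: incomplete discrimination between the two C4 methyl groups, or reduction of the lactone and catalyst deactivation during the silylation. The fallback replaces hydroxyl-directed silylation by oxime-directed palladation; it sets out from 28 and returns at 31. Dess–Martin oxidation should give the 3-ketone F4 and NH2OH·HCl/NaOAc its (E)-oxime F5. Pd(OAc)2 (5 mol%) and PhI(OAc)2 in AcOH/Ac2O should convert F5, through a five-membered palladacycle at the equatorial 4α-methyl, into the 18-acetoxy O-acetyl oxime F6. NaHSO3 and then dilute acid should cleave the oxime to the acetoxy ketone F7, NaBH4 should reduce it to the 3β-alcohol F8, and K2CO3 in MeOH with acidic work-up should remove the acetate and give 31.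

**Further compounds**
F1 | step 15 | (1R,2R,4aS,6S,8aS)-1-(5-hydroxy-3-methylidenepentyl)-2,5,5,8a-tetramethyl-6-(triethylsilyloxy)decahydronaphthalen-1-ol | C[C@@H]1CC[C@H]2C(C)(C)[C@@H](O[Si](CC)(CC)CC)CC[C@]2(C)[C@@]1(O)CCC(=C)CCO
F2 | step 15 | (1R,2R,4aS,6S,8aS)-1-{2-[(2S)-2-(2-hydroxyethyl)oxiran-2-yl]ethyl}-2,5,5,8a-tetramethyl-6-(triethylsilyloxy)decahydronaphthalen-1-ol | C[C@@H]1CC[C@H]2C(C)(C)[C@@H](O[Si](CC)(CC)CC)CC[C@]2(C)[C@@]1(O)CC[C@@]3(CO3)CCO
F3 | step 15 | (13R)-9α,13-epoxy-3β-(triethylsilyloxy)labdane-15,16-diol | C[C@@H]1CC[C@H]2C(C)(C)[C@@H](O[Si](CC)(CC)CC)CC[C@]2(C)[C@@]12CC[C@](CO)(CCO)O2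
F4 | step 17 | (13R)-9α,13-epoxy-3-oxolabdan-15,16-olide | C[C@@H]1CC[C@H]2C(C)(C)C(=O)CC[C@]2(C)[C@@]12CC[C@@]1(COC(=O)C1)O2
F5 | step 17 | (E)-oxime of F4 | C[C@@H]1CC[C@H]2C(C)(C)/C(=N/O)CC[C@]2(C)[C@@]12CC[C@@]1(COC(=O)C1)O2
F6 | step 17 | (E)-O-acetyl oxime of (13R)-18-acetoxy-9α,13-epoxy-3-oxolabdan-15,16-olide | C[C@@H]1CC[C@H]2[C@](C)(COC(C)=O)/C(=N/OC(C)=O)CC[C@]2(C)[C@@]12CC[C@@]1(COC(=O)C1)O2
F7 | step 17 | (13R)-18-acetoxy-9α,13-epoxy-3-oxolabdan-15,16-olide | C[C@@H]1CC[C@H]2[C@](C)(COC(C)=O)C(=O)CC[C@]2(C)[C@@]12CC[C@@]1(COC(=O)C1)O2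
F8 | step 17 | (13R)-18-acetoxy-9α,13-epoxy-3β-hydroxylabdan-15,16-olide | C[C@@H]1CC[C@H]2[C@](C)(COC(C)=O)[C@@H](O)CC[C@]2(C)[C@@]12CC[C@@]1(COC(=O)C1)O2
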